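**Plan**
- The six-membered carbocycle (C1 quaternary carbon, C2 ketone, C3 side-chain carbon, C4 pyranone oxygen carbon, C5 acyl carbon, C6 enol carbon) alternates three oxygen-bearing carbons (C2, C4, C6) with three carbon-substituted ones (C1, C3, C5). A vinylketene and an ynol ether write exactly this pattern regiospecifically, so the arene form of this ring is the pivot.
- Retrosynthetic cuts, in order: the side-chain ester; C1–prenyl (dearomative allylation); O4–CMe2 and C5–C(=O) of the pyranone; then C5–C6 and C3–C4 of the arene, with C1–C6 opened and re-closed, giving a 3-silyloxycyclobutenone and (triisopropylsilyloxy)ethyne; last, two bonds of the cyclobutenone, giving an alkylketene and a side-chain silyloxyalkyne.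
- Forward: a trans-cyclobutane acid and an (R)-configured silyloxyalkyne join in a ketene [2+2] (four-membered ring); benzannulation builds the benzene ring; fluoride-triggered oxa-Michael addition closes the pyranone on O4; prenylation at C1 dearomatises; the tert-butyl ester is cleaved last, because a free acid beside the C2 phenol could lactonise.
- Stereochemistry: cyclobutane C2 from a rhodium/chiral-diene 1,4-addition, with the ester set trans by equilibration; the side-chain centre from auxiliary-controlled alkylation; quaternary C1 from ligand-controlled palladium prenylation.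

Key step: step 16

Assumption: the sense of induction of the chiral diene (step 4) is taken to give the drawn configurations; the ligand antipode is used if a first run shows the opposite sense. The Trost ligand enantiomer (step 23) is chosen to deliver 42, as checked in a first run.

Notation: C1–C6 are the carbocycle carbons as numbered in the plan; CbCH2 = trans-[3,3-dimethyl-2-(prop-1-en-2-yl)cyclobutyl]methyl with the isopropenyl-bearing ring carbon R (geometry as in the SMILES); SC = (3R)-1-tert-butoxy-1-oxohexan-3-yl; TIPS = tri(propan-2-yl)silyl.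

**Route**

Step 1
Reactants: 1 3,3-dimethylcyclobutane-1-carboxylic acid
Product: 2 ethyl 3,3-dimethylcyclobutane-1-carboxylate
Conditions: EtOH, H2SO4 (cat.), reflux
Reagents that add atoms: ethanol CCO
Why: Fischer esterification of an unhindered acid provides the ester needed for enolate chemistry; no stereocentre is involved.

Step 2
Reactants: 2 ethyl 3,3-dimethylcyclobutane-1-carboxylate
Product: 3 ethyl 1-bromo-3,3-dimethylcyclobutane-1-carboxylate
Conditions: LiN(i-Pr)2, THF, −78 °C; then CBr4, −78 °C to rt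
Reagents that add atoms: carbon tetrabromide BrC(Br)(Br)Br
Why: Electrophilic α-bromination of the lithium ester enolate at its only α-carbon; the product is achiral.

Step 3
Reactants: 3 ethyl 1-bromo-3,3-dimethylcyclobutane-1-carboxylate
Product: 4 ethyl 3,3-dimethylcyclobut-1-ene-1-carboxylate
Conditions: DBU, THF, 60 °C
Reagents that add atoms: none
Why: E2 dehydrobromination of the tertiary α-bromo ester; the two β-methylene groups are equivalent by symmetry, so only one cyclobutene ester can form.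

Step 4
Reactants: 4 ethyl 3,3-dimethylcyclobut-1-ene-1-carboxylate; 5 4,4,5,5-tetramethyl-2-(prop-1-en-2-yl)-1,3,2-dioxaborolane
Product: 6 ethyl (1R,2R)-3,3-dimethyl-2-(prop-1-en-2-yl)cyclobutane-1-carboxylate (trans)
Conditions: [RhCl(C2H4)2]2 (cat.), (S,S)-2,5-diphenylbicyclo[2.2.2]octa-2,5-diene, KOH (aq., substoichiometric), 1,4-dioxane, 50 °C; then NaOEt (cat.), EtOH, rt
Reagents that add atoms: none
Why: Hayashi–Miyaura rhodium-catalysed asymmetric 1,4-addition: the isopropenyl–rhodium species adds to the strained enoate at C2 on the face chosen by the chiral diene (C2 = R), and protonation followed by ethoxide equilibration leaves the ester trans to isopropenyl (C1 = R).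

Step 5
Reactants: 6 ethyl (1R,2R)-3,3-dimethyl-2-(prop-1-en-2-yl)cyclobutane-1-carboxylate
Product: 7 (1R,2R)-3,3-dimethyl-2-(prop-1-en-2-yl)cyclobutane-1-carbaldehyde
Conditions: i-Bu2AlH, CH2Cl2, −78 °C; aq. potassium sodium tartrate
Reagents that add atoms: none
Why: Partial ester reduction through the aluminium hemiacetal, which is stable at −78 °C and collapses only on work-up; the alkene is untouched and the trans arrangement is the thermodynamic one.

Step 6
Reactants: 7 (1R,2R)-3,3-dimethyl-2-(prop-1-en-2-yl)cyclobutane-1-carbaldehyde; 8 2,2-dimethyl-1,3-dioxane-4,6-dione (Meldrum's acid)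
Product: 10 5-{[(1R,2R)-3,3-dimethyl-2-(prop-1-en-2-yl)cyclobutyl]methyl}-2,2-dimethyl-1,3-dioxane-4,6-dione, via alkylidene Meldrum's acid 9 (not isolated)
Conditions: diethyl 2,6-dimethyl-1,4-dihydropyridine-3,5-dicarboxylate (Hantzsch ester), L-proline (cat.), EtOH, rt
Reagents that add atoms: none
Why: Organocatalytic reductive alkylation (Knoevenagel condensation, then Hantzsch ester transfer hydrogenation of the alkylidene) adds the two-carbon unit without touching the isopropenyl group; no stereocentre is created and the trans ring is the thermodynamic arrangement.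

Step 7
Reactants: 10 5-{[(1R,2R)-3,3-dimethyl-2-(prop-1-en-2-yl)cyclobutyl]methyl}-2,2-dimethyl-1,3-dioxane-4,6-dione
Product: 11 3-[(1R,2R)-3,3-dimethyl-2-(prop-1-en-2-yl)cyclobutyl]propanoic acid
Conditions: pyridine/H2O, 100 °C
Reagents that add atoms: water O
Why: Hydrolysis of the Meldrum's acid ring and thermal decarboxylation of the malonic acid (malonate-type degradation) under weakly basic conditions that spare the acid-sensitive isopropenylcyclobutane.

Step 8
Reactants: 12 (4S)-4-benzyl-1,3-oxazolidin-2-one; 13 pentanoyl chloride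
Product: 14 (4S)-4-benzyl-3-pentanoyl-1,3-oxazolidin-2-one
Conditions: n-BuLi, THF, −78 °C; then 13, −78 to 0 °C
Reagents that add atoms: none
Why: N-acylation of the lithiated oxazolidinone installs the chiral auxiliary; no new stereocentre.

Step 9
Reactants: 14 (4S)-4-benzyl-3-pentanoyl-1,3-oxazolidin-2-one; 15 tert-butyl bromoacetate
Product: 16 tert-butyl (3R)-3-{[(4S)-4-benzyl-2-oxo-1,3-oxazolidin-3-yl]carbonyl}hexanoate
Conditions: NaN(SiMe3)2, THF, −78 °C; then 15, −78 to −40 °C
Reagents that add atoms: none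
Why: Evans alkylation: the chelated Z-sodium enolate is alkylated on the face away from the benzyl group, which sets the side-chain centre as 3R.

Step 10
Reactants: 16 tert-butyl (3R)-3-{[(4S)-4-benzyl-2-oxo-1,3-oxazolidin-3-yl]carbonyl}hexanoate
Product: 17 tert-butyl (3R)-3-(hydroxymethyl)hexanoate
Conditions: LiBH4, H2O (1 equiv), THF, 0 °C
Reagents that add atoms: none
Why: Reductive auxiliary removal: LiBH4 reduces the exocyclic imide carbonyl and leaves the tert-butyl ester; the stereocentre is not enolised, and the product is kept cold and used at once to avoid lactonisation.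

Step 11
Reactants: 17 tert-butyl (3R)-3-(hydroxymethyl)hexanoate
Product: 18 tert-butyl (3R)-3-formylhexanoate
Conditions: Dess–Martin periodinane, NaHCO3, CH2Cl2, 0 °C to rt
Reagents that add atoms: none
Why: Dess–Martin oxidation under buffered, non-basic conditions gives the aldehyde without epimerising the adjacent centre.

Step 12
Reactants: 18 tert-butyl (3R)-3-formylhexanoate
Product: 19 tert-butyl (3R)-3-ethynylhexanoate
Conditions: dimethyl (1-diazo-2-oxopropyl)phosphonate, K2CO3, MeOH, 0 °C to rt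
Reagents that add atoms: dimethyl (1-diazo-2-oxopropyl)phosphonate CC(=O)C(=[N+]=[N-])P(=O)(OC)OC
Why: Seyferth–Gilbert homologation in the Ohira–Bestmann variant turns the aldehyde into the terminal alkyne under mild carbonate conditions; the α-alkyl aldehyde should be trapped faster than it enolises.

Step 13
Reactants: 19 tert-butyl (3R)-3-ethynylhexanoate
Product: 21 tert-butyl (3R)-3-[(TIPS-oxy)ethynyl]hexanoate, via lithium ynolate 20 (not isolated)
Conditions: n-BuLi, THF, −78 °C; LiOOt-Bu (from t-BuOOH and LiN(SiMe3)2), −78 to 0 °C; then i-Pr3SiOTf, −78 °C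
Reagents that add atoms: lithium tert-butyl peroxide [Li+].[O-]OC(C)(C)C; triisopropylsilyl trifluoromethanesulfonate CC(C)[Si](OS(=O)(=O)C(F)(F)F)(C(C)C)C(C)C
Why: Acetylide oxidation: deprotonation of the alkyne at −78 °C outpaces attack on the tert-butyl ester, the acetylide takes electrophilic oxygen from the lithium peroxide to give the ynolate, and the bulky silyl triflate silylates it on oxygen; the propargylic centre is not acidic enough to epimerise.

Step 14
Reactants: 22 acetylene
Product: 24 (triisopropylsilyloxy)ethyne, via lithium ethynolate 23 (not isolated)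
Conditions: acetylene (excess), n-BuLi, THF, −78 °C; LiOOt-Bu (from t-BuOOH and LiN(SiMe3)2), −78 to −20 °C; then i-Pr3SiOTf, −78 °C
Reagents that add atoms: lithium tert-butyl peroxide [Li+].[O-]OC(C)(C)C; triisopropylsilyl trifluoromethanesulfonate CC(C)[Si](OS(=O)(=O)C(F)(F)F)(C(C)C)C(C)C
Why: The same acetylide oxidation and O-silylation applied to monolithium acetylide gives the parent silyl ynol ether, purified by distillation.

Step 15
Reactants: 11 3-[(1R,2R)-3,3-dimethyl-2-(prop-1-en-2-yl)cyclobutyl]propanoic acid; 21 tert-butyl (3R)-3-[(TIPS-oxy)ethynyl]hexanoate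
Product: 27 4-(CbCH2)-2-(SC)-3-(TIPSO)cyclobut-2-en-1-one (both C4 epimers), via acid chloride 25 (not isolated), via ketene 26 (not isolated)
Conditions: 11, 1-chloro-N,N,2-trimethylprop-1-en-1-amine, CH2Cl2, 0 °C to rt; then slow addition to 21 and Et3N, CH2Cl2, rt
Reagents that add atoms: none
Why: Ketene–ynol ether [2+2] cycloaddition: the acid chloride is made without HCl, the ketene formed by dehydrochlorination is attacked at its carbonyl carbon by the nucleophilic β-carbon of the silyloxyalkyne, and ring closure gives the 3-silyloxycyclobutenone with the ketene substituent on the sp3 carbon; the new ring CH centre forms as a mixture that the next step erases.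

Step 16
Reactants: 27 4-(CbCH2)-2-(SC)-3-(TIPSO)cyclobut-2-en-1-one; 24 (triisopropylsilyloxy)ethyne
Product: 32 phenol (C1-CbCH2 / C2-OTIPS / C3-SC / C4-OTIPS / C5-H / C6-OH), via vinylketene 28 (not isolated), via 4-vinylcyclobutenone 29 (not isolated), via dienylketene 30 (not isolated), via cyclohexadienone 31 (not isolated)
Conditions: 24 (2 equiv), toluene, 80 °C
Reagents that add atoms: none
Why: Thermal 4π opening of 27 gives vinylketene 28, whose electrophilic carbonyl carbon (future C6) is attacked by the nucleophilic CH carbon of ynol ether 24 while its α-carbon (C3) bonds to the oxygen-bearing alkyne carbon, a regiospecific [2+2] to 29. A second 4π opening gives dienylketene 30, and a thermally allowed disrotatory 6π electrocyclisation re-forms C1–C6 and closes the six-membered carbocycle as dienone 31, which tautomerises to phenol 32. The closest known reaction type is the Danheiser benzannulation of cyclobutenones with silyloxyalkynes. No stereocentre is created and the ring CH centre of 27 is erased, so both epimers converge while the remote cyclobutane and side-chain centres are untouched at 80 °C. The step needs regiocontrol in the [2+2] and chemoselectivity over the isopropenyl alkene and the ester; the first is secured by the matched polarity of ketene and ynol ether, the second by the much higher ketenophilicity of the silyloxyalkyne, and each stage is driven by release of four-membered ring strain and finally by aromatisation.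

Step 17
Reactants: 32 phenol (C6-OH free / C5-H)
Product: 33 3-(CbCH2)-2-hydroxy-5-(SC)-4,6-bis(TIPSO)benzaldehyde (C5-CHO)
Conditions: MgCl2, Et3N, (CH2O)n, THF, reflux
Reagents that add atoms: formaldehyde (as paraformaldehyde) C=O
Why: Casnati–Skattebøl ortho-formylation: the magnesium phenoxide delivers formaldehyde to C5, the only unsubstituted carbon ortho to the free hydroxyl, and hydride transfer to a second formaldehyde gives the aldehyde.

Step 18
Reactants: 33 3-(CbCH2)-2-hydroxy-5-(SC)-4,6-bis(TIPSO)benzaldehyde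
Product: 34 2-(allyloxy)-3-(CbCH2)-5-(SC)-4,6-bis(TIPSO)benzaldehyde
Conditions: allyl bromide, K2CO3, DMF, rt
Reagents that add atoms: allyl bromide C=CCBr
Why: Williamson etherification of the only free phenol (O6); the allyl group keeps O6 out of the later pyranone closure and is removable without acid.

Step 19
Reactants: 34 2-(allyloxy)-3-(CbCH2)-5-(SC)-4,6-bis(TIPSO)benzaldehyde; 35 2-methylprop-1-en-1-ylmagnesium bromide
Product: 36 1-[2-(allyloxy)-3-(CbCH2)-5-(SC)-4,6-bis(TIPSO)phenyl]-3-methylbut-2-en-1-ol (both carbinol epimers)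
Conditions: THF, −78 to −20 °C; aq. NH4Cl
Reagents that add atoms: none
Why: Grignard 1,2-addition to the aldehyde is much faster than attack on the tert-butyl ester at low temperature; the carbinol centre forms unselectively and is removed by the next oxidation.

Step 20
Reactants: 36 1-[2-(allyloxy)-3-(CbCH2)-5-(SC)-4,6-bis(TIPSO)phenyl]-3-methylbut-2-en-1-ol
Product: 37 1-[2-(allyloxy)-3-(CbCH2)-5-(SC)-4,6-bis(TIPSO)phenyl]-3-methylbut-2-en-1-one
Conditions: Dess–Martin periodinane, NaHCO3, CH2Cl2, 0 °C to rt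
Reagents that add atoms: none
Why: Dess–Martin oxidation of the benzylic and allylic alcohol to the aryl enone under buffered, non-acidic conditions.

Step 21
Reactants: 37 1-[2-(allyloxy)-3-(CbCH2)-5-(SC)-4,6-bis(TIPSO)phenyl]-3-methylbut-2-en-1-one
Product: 39 5-(allyloxy)-6-(CbCH2)-7-hydroxy-2,2-dimethyl-8-(SC)chroman-4-one, via bis-phenol enone 38 (not isolated)
Conditions: Bu4NF, THF, 0 °C to rt; aq. NH4Cl
Reagents that add atoms: none
Why: Fluoride cleaves both aryl silyl ethers, and the C4 phenoxide, the only free oxygen ortho to the enone because O6 is allylated, closes the pyranone by 6-endo-trig oxa-Michael addition; the new ring carbon is not stereogenic.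

Step 22
Reactants: 39 5-(allyloxy)-6-(CbCH2)-7-hydroxy-2,2-dimethyl-8-(SC)chroman-4-one
Product: 40 6-(CbCH2)-5,7-dihydroxy-2,2-dimethyl-8-(SC)chroman-4-one
Conditions: Pd(PPh3)4 (cat.), morpholine, THF, rt
Reagents that add atoms: none
Why: Tsuji–Trost deallylation: zerovalent palladium ionises the aryl allyl ether and morpholine captures the π-allyl unit, freeing the C6 hydroxyl under neutral conditions that leave ester and alkenes alone.

Step 23
Reactants: 40 6-(CbCH2)-5,7-dihydroxy-2,2-dimethyl-8-(SC)chroman-4-one; 41 3-methylbut-2-en-1-yl acetate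
Product: 42 tert-butyl (3R)-3-[(6R)-6-(CbCH2)-5-hydroxy-2,2-dimethyl-6-(3-methylbut-2-en-1-yl)-4,7-dioxo-3,4,6,7-tetrahydro-2H-chromen-8-yl]hexanoate
Conditions: Pd2(dba)3·CHCl3 (cat.), DACH-phenyl Trost ligand (enantiomer that gives 42), Cs2CO3, 41 (1.05 equiv), 1,4-dioxane, rt
Reagents that add atoms: none
Why: Proposed new method: zerovalent palladium ionises prenyl acetate to a π-prenyl cation that the caesium phenoxide of 40 attacks outer-sphere at the unhindered CH2 terminus through C1, the ring carbon ortho to both free oxygens and para to the ring ether oxygen; O-prenylation is reversible under the catalyst and C–C bond formation is not, so material should funnel to the C1-prenyl dienone, and the chiral pocket of the Trost ligand is expected to distinguish the two faces of the planar nucleophile and set C1 as R, the remote stereocentres giving no useful bias; the closest known reaction types are the palladium-catalysed asymmetric allylic dearomatisation of naphthols and the base-mediated dearomative prenylation of acylphloroglucinols.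

Step 24
Reactants: 42 tert-butyl ester of the target
Product: 44 (3R)-3-[(6R)-6-{[(1S,2R)-3,3-dimethyl-2-(prop-1-en-2-yl)cyclobutyl]methyl}-5-hydroxy-2,2-dimethyl-6-(3-methylbut-2-en-1-yl)-4,7-dioxo-3,4,6,7-tetrahydro-2H-chromen-8-yl]hexanoic acid (CNP0358381.1), via bis-trimethylsilyl derivative 43 (not isolated)
Conditions: Me3SiOTf, 2,6-lutidine, CH2Cl2, 0 °C; then aq. NaH2PO4 (pH 5), THF
Reagents that add atoms: none
Why: Silyl triflate-mediated tert-butyl ester cleavage (carbonyl silylation, loss of isobutene to the base) under aprotic buffered conditions spares the isopropenylcyclobutane, prenyl and enol ether units, and mild aqueous hydrolysis of the silyl ester and silyl enol ether frees the acid; no stereocentre is touched.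

**Compound list**

1 | 3,3-dimethylcyclobutane-1-carboxylic acid | CC1(C)CC(C(=O)O)C1 | starting material
2 | ethyl 3,3-dimethylcyclobutane-1-carboxylate | CCOC(=O)C1CC(C)(C)C1 | intermediate
3 | ethyl 1-bromo-3,3-dimethylcyclobutane-1-carboxylate | CCOC(=O)C1(Br)CC(C)(C)C1 | intermediate
4 | ethyl 3,3-dimethylcyclobut-1-ene-1-carboxylate | CCOC(=O)C1=CC(C)(C)C1 | intermediate
5 | 4,4,5,5-tetramethyl-2-(prop-1-en-2-yl)-1,3,2-dioxaborolane | C=C(C)B1OC(C)(C)C(C)(C)O1 | starting material
6 | ethyl (1R,2R)-3,3-dimethyl-2-(prop-1-en-2-yl)cyclobutane-1-carboxylate | C=C(C)[C@H]1[C@H](C(=O)OCC)CC1(C)C | intermediate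
7 | (1R,2R)-3,3-dimethyl-2-(prop-1-en-2-yl)cyclobutane-1-carbaldehyde | C=C(C)[C@H]1[C@H](C=O)CC1(C)C | intermediate
8 | 2,2-dimethyl-1,3-dioxane-4,6-dione (Meldrum's acid) | CC1(C)OC(=O)CC(=O)O1 | starting material
9 | 5-{[(1S,2R)-3,3-dimethyl-2-(prop-1-en-2-yl)cyclobutyl]methylidene}-2,2-dimethyl-1,3-dioxane-4,6-dione | C=C(C)[C@H]1[C@H](C=C2C(=O)OC(C)(C)OC2=O)CC1(C)C | intermediate
10 | 5-{[(1R,2R)-3,3-dimethyl-2-(prop-1-en-2-yl)cyclobutyl]methyl}-2,2-dimethyl-1,3-dioxane-4,6-dione | C=C(C)[C@H]1[C@H](CC2C(=O)OC(C)(C)OC2=O)CC1(C)C | intermediate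
11 | 3-[(1R,2R)-3,3-dimethyl-2-(prop-1-en-2-yl)cyclobutyl]propanoic acid | C=C(C)[C@H]1[C@H](CCC(=O)O)CC1(C)C | intermediate
12 | (4S)-4-benzyl-1,3-oxazolidin-2-one | O=C1N[C@@H](Cc2ccccc2)CO1 | starting material
13 | pentanoyl chloride | CCCCC(=O)Cl | starting material
14 | (4S)-4-benzyl-3-pentanoyl-1,3-oxazolidin-2-one | CCCCC(=O)N1[C@@H](Cc2ccccc2)COC1=O | intermediate
15 | tert-butyl bromoacetate | CC(C)(C)OC(=O)CBr | starting material
16 | tert-butyl (3R)-3-{[(4S)-4-benzyl-2-oxo-1,3-oxazolidin-3-yl]carbonyl}hexanoate | CCC[C@H](CC(=O)OC(C)(C)C)C(=O)N1[C@@H](Cc2ccccc2)COC1=O | intermediate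
17 | tert-butyl (3R)-3-(hydroxymethyl)hexanoate | CCC[C@H](CC(=O)OC(C)(C)C)CO | intermediate
18 | tert-butyl (3R)-3-formylhexanoate | CCC[C@H](CC(=O)OC(C)(C)C)C=O | intermediate
19 | tert-butyl (3R)-3-ethynylhexanoate | CCC[C@H](CC(=O)OC(C)(C)C)C#C | intermediate
20 | lithium (3R)-5-tert-butoxy-5-oxo-3-propylpent-1-yn-1-olate (lithium ynolate) | CCC[C@H](CC(=O)OC(C)(C)C)C#C[O-].[Li+] | intermediate
21 | tert-butyl (3R)-3-[(TIPS-oxy)ethynyl]hexanoate | CCC[C@H](CC(=O)OC(C)(C)C)C#CO[Si](C(C)C)(C(C)C)C(C)C | intermediate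
22 | acetylene | C#C | starting material
23 | lithium ethynolate | [Li+].[O-]C#C | intermediate
24 | (triisopropylsilyloxy)ethyne | C#CO[Si](C(C)C)(C(C)C)C(C)C | intermediate
25 | 3-[(1R,2R)-3,3-dimethyl-2-(prop-1-en-2-yl)cyclobutyl]propanoyl chloride | C=C(C)[C@H]1[C@H](CCC(=O)Cl)CC1(C)C | intermediate
26 | 3-[(1R,2R)-3,3-dimethyl-2-(prop-1-en-2-yl)cyclobutyl]prop-1-en-1-one (alkylketene) | C=C(C)[C@H]1[C@H](CC=C=O)CC1(C)C | intermediate
27 | 4-(CbCH2)-2-(SC)-3-(TIPSO)cyclobut-2-en-1-one, both C4 epimers | C=C(C)[C@H]1[C@H](CC2C(=O)C([C@H](CCC)CC(=O)OC(C)(C)C)=C2O[Si](C(C)C)(C(C)C)C(C)C)CC1(C)C | intermediate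
28 | 4-(CbCH2)-2-(SC)-3-(TIPSO)buta-1,3-dien-1-one (vinylketene) | C=C(C)[C@H]1[C@H](CC=C(O[Si](C(C)C)(C(C)C)C(C)C)C(=C=O)[C@H](CCC)CC(=O)OC(C)(C)C)CC1(C)C | intermediate
29 | 4-[2-(CbCH2)-1-(TIPSO)ethenyl]-4-(SC)-3-(TIPSO)cyclobut-2-en-1-one | C=C(C)[C@H]1[C@H](CC=C(O[Si](C(C)C)(C(C)C)C(C)C)C2([C@H](CCC)CC(=O)OC(C)(C)C)C(=O)C=C2O[Si](C(C)C)(C(C)C)C(C)C)CC1(C)C | intermediate
30 | 6-(CbCH2)-4-(SC)-3,5-bis(TIPSO)hexa-1,3,5-trien-1-one (dienylketene) | C=C(C)[C@H]1[C@H](CC=C(O[Si](C(C)C)(C(C)C)C(C)C)C([C@H](CCC)CC(=O)OC(C)(C)C)=C(C=C=O)O[Si](C(C)C)(C(C)C)C(C)C)CC1(C)C | intermediate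
31 | 6-(CbCH2)-4-(SC)-3,5-bis(TIPSO)cyclohexa-2,4-dien-1-one | C=C(C)[C@H]1[C@H](CC2C(=O)C=C(O[Si](C(C)C)(C(C)C)C(C)C)C([C@H](CCC)CC(=O)OC(C)(C)C)=C2O[Si](C(C)C)(C(C)C)C(C)C)CC1(C)C | intermediate
32 | 2-(CbCH2)-4-(SC)-3,5-bis(TIPSO)phenol (target numbering: C1 CbCH2, C2 OTIPS, C3 SC, C4 OTIPS, C5 H, C6 OH; cyclobutane 1S,2R) | C=C(C)[C@H]1[C@H](Cc2c(O)cc(O[Si](C(C)C)(C(C)C)C(C)C)c([C@H](CCC)CC(=O)OC(C)(C)C)c2O[Si](C(C)C)(C(C)C)C(C)C)CC1(C)C | intermediate
33 | 3-(CbCH2)-2-hydroxy-5-(SC)-4,6-bis(TIPSO)benzaldehyde | C=C(C)[C@H]1[C@H](Cc2c(O)c(C=O)c(O[Si](C(C)C)(C(C)C)C(C)C)c([C@H](CCC)CC(=O)OC(C)(C)C)c2O[Si](C(C)C)(C(C)C)C(C)C)CC1(C)C | intermediate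
34 | 2-(allyloxy)-3-(CbCH2)-5-(SC)-4,6-bis(TIPSO)benzaldehyde | C=C(C)[C@H]1[C@H](Cc2c(OCC=C)c(C=O)c(O[Si](C(C)C)(C(C)C)C(C)C)c([C@H](CCC)CC(=O)OC(C)(C)C)c2O[Si](C(C)C)(C(C)C)C(C)C)CC1(C)C | intermediate
35 | 2-methylprop-1-en-1-ylmagnesium bromide | CC(C)=C[Mg]Br | starting material
36 | 1-[2-(allyloxy)-3-(CbCH2)-5-(SC)-4,6-bis(TIPSO)phenyl]-3-methylbut-2-en-1-ol, both carbinol epimers | C=C(C)[C@H]1[C@H](Cc2c(OCC=C)c(C(O)C=C(C)C)c(O[Si](C(C)C)(C(C)C)C(C)C)c([C@H](CCC)CC(=O)OC(C)(C)C)c2O[Si](C(C)C)(C(C)C)C(C)C)CC1(C)C | intermediate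
37 | 1-[2-(allyloxy)-3-(CbCH2)-5-(SC)-4,6-bis(TIPSO)phenyl]-3-methylbut-2-en-1-one | C=C(C)[C@H]1[C@H](Cc2c(OCC=C)c(C(=O)C=C(C)C)c(O[Si](C(C)C)(C(C)C)C(C)C)c([C@H](CCC)CC(=O)OC(C)(C)C)c2O[Si](C(C)C)(C(C)C)C(C)C)CC1(C)C | intermediate
38 | 1-[2-(allyloxy)-3-(CbCH2)-4,6-dihydroxy-5-(SC)phenyl]-3-methylbut-2-en-1-one | C=C(C)[C@H]1[C@H](Cc2c(OCC=C)c(C(=O)C=C(C)C)c(O)c([C@H](CCC)CC(=O)OC(C)(C)C)c2O)CC1(C)C | intermediate
39 | 5-(allyloxy)-6-(CbCH2)-7-hydroxy-2,2-dimethyl-8-(SC)chroman-4-one | C=C(C)[C@H]1[C@H](Cc2c(OCC=C)c3c(c([C@H](CCC)CC(=O)OC(C)(C)C)c2O)OC(C)(C)CC3=O)CC1(C)C | intermediate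
40 | 6-(CbCH2)-5,7-dihydroxy-2,2-dimethyl-8-(SC)chroman-4-one | C=C(C)[C@H]1[C@H](Cc2c(O)c3c(c([C@H](CCC)CC(=O)OC(C)(C)C)c2O)OC(C)(C)CC3=O)CC1(C)C | intermediate
41 | 3-methylbut-2-en-1-yl acetate (prenyl acetate) | CC(C)=CCOC(C)=O | starting material
42 | tert-butyl (3R)-3-[(6R)-6-{[(1S,2R)-3,3-dimethyl-2-(prop-1-en-2-yl)cyclobutyl]methyl}-5-hydroxy-2,2-dimethyl-6-(3-methylbut-2-en-1-yl)-4,7-dioxo-3,4,6,7-tetrahydro-2H-chromen-8-yl]hexanoate | C=C(C)[C@H]1[C@H](C[C@]2(CC=C(C)C)C(=O)C([C@H](CCC)CC(=O)OC(C)(C)C)=C3OC(C)(C)CC(=O)C3=C2O)CC1(C)C | intermediate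
43 | trimethylsilyl ester of the target with the C6 enol also trimethylsilylated | C=C(C)[C@H]1[C@H](C[C@]2(CC=C(C)C)C(=O)C([C@H](CCC)CC(=O)O[Si](C)(C)C)=C3OC(C)(C)CC(=O)C3=C2O[Si](C)(C)C)CC1(C)C | intermediate
44 | (3R)-3-[(6R)-6-{[(1S,2R)-3,3-dimethyl-2-(prop-1-en-2-yl)cyclobutyl]methyl}-5-hydroxy-2,2-dimethyl-6-(3-methylbut-2-en-1-yl)-4,7-dioxo-3,4,6,7-tetrahydro-2H-chromen-8-yl]hexanoic acid (CNP0358381.1) | C=C(C)[C@H]1[C@H](C[C@]2(CC=C(C)C)C(=O)C([C@H](CCC)CC(=O)O)=C3OC(C)(C)CC(=O)C3=C2O)CC1(C)C | target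

**Step count**
Total: 24 steps. Longest linear sequence: 17 steps (steps 1–7, then 15–24). The alkyne branch (steps 8–13) and the ynol ether (step 14) are convergent side branches.

**Steps most likely to fail**

1. Step 23 (the step that carries the label). Facial selectivity at the planar phenoxide may be poor, attack may occur through C3 or oxygen instead of C1, or the π-prenyl unit may be attacked at its tertiary terminus. The fallback sets out from 40 and uses the known base-mediated dearomative C-prenylation of acylphloroglucinols: prenyl bromide with NaOMe in MeOH at 0 °C should alkylate C1 without facial control, giving 42 together with its C1 epimer, tert-butyl (3R)-3-[(6S)-…]hexanoate F1. The two are diastereomers and are separated by preparative HPLC, and the route is rejoined at 42.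

2. Step 4. Insertion at the β-carbon next to the quaternary carbon may be slow, so that protodeboronation of the alkenylboronate wins, or enantiofacial discrimination may be low. The fallback sets out from 4 and replaces catalytic induction by a covalently bound auxiliary with diastereomer separation. Saponification (LiOH, THF/H2O) gives 3,3-dimethylcyclobut-1-ene-1-carboxylic acid F2. Its pivalic mixed anhydride acylates lithiated auxiliary F7, as the enantiomer that delivers the (1R,2R) adduct, to give the N-enoyl oxazolidinone F3. Conjugate addition of isopropenylmagnesium bromide with CuBr·SMe2 (THF, −78 to −20 °C) gives diastereomeric adducts, from which the trans (1R,2R) imide F4 is purified by chromatography. Ethanolysis with EtOMgBr releases the auxiliary and rejoins the route at 6.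

3. Step 17. C–C bond formation at C5 may stall because the position is crowded between the hydroxyl and a bulky silyl ether, and prolonged heating may cost a silyl group. The fallback sets out from 32 and replaces phenoxide-directed formylation by halogenation and metalation. NBS in CH2Cl2 at −78 °C brominates the only free ring position to give the C5-bromo phenol F5, and allyl bromide with K2CO3 gives the C5-bromo O6-allyl ether F6. Bromine–lithium exchange with t-BuLi at −100 °C (cold enough to outrun silyl migration and ester attack), then addition of 3-methylbut-2-enal, rejoins the route at 36.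

**Further compounds**

F1 | step 23 | tert-butyl (3R)-3-[(6S)-6-{[(1S,2R)-3,3-dimethyl-2-(prop-1-en-2-yl)cyclobutyl]methyl}-5-hydroxy-2,2-dimethyl-6-(3-methylbut-2-en-1-yl)-4,7-dioxo-3,4,6,7-tetrahydro-2H-chromen-8-yl]hexanoate (C1 epimer of 42) | C=C(C)[C@H]1[C@H](C[C@@]2(CC=C(C)C)C(=O)C([C@H](CCC)CC(=O)OC(C)(C)C)=C3OC(C)(C)CC(=O)C3=C2O)CC1(C)C
F2 | step 4 | 3,3-dimethylcyclobut-1-ene-1-carboxylic acid | CC1(C)C=C(C(=O)O)C1
F3 | step 4 | 4-benzyl-3-[(3,3-dimethylcyclobut-1-en-1-yl)carbonyl]-1,3-oxazolidin-2-one | CC1(C)C=C(C(=O)N2C(Cc3ccccc3)COC2=O)C1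
F4 | step 4 | 4-benzyl-3-{[(1R,2R)-3,3-dimethyl-2-(prop-1-en-2-yl)cyclobutyl]carbonyl}-1,3-oxazolidin-2-one | C=C(C)[C@H]1[C@H](C(=O)N2C(Cc3ccccc3)COC2=O)CC1(C)C
F5 | step 17 | 6-bromo-2-(CbCH2)-4-(SC)-3,5-bis(TIPSO)phenol (C5-bromo phenol) | C=C(C)[C@H]1[C@H](Cc2c(O)c(Br)c(O[Si](C(C)C)(C(C)C)C(C)C)c([C@H](CCC)CC(=O)OC(C)(C)C)c2O[Si](C(C)C)(C(C)C)C(C)C)CC1(C)C
F6 | step 17 | allyl ether of F5 (C5-bromo, O6-allyl) | C=C(C)[C@H]1[C@H](Cc2c(OCC=C)c(Br)c(O[Si](C(C)C)(C(C)C)C(C)C)c([C@H](CCC)CC(=O)OC(C)(C)C)c2O[Si](C(C)C)(C(C)C)C(C)C)CC1(C)C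
F7 | step 4 | 4-benzyl-1,3-oxazolidin-2-one (a single enantiomer; the SMILES of F3, F4 and F7 omit the configuration of the auxiliary) | O=C1NC(Cc2ccccc2)CO1
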